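## Retrosynthetic overview

- The target is traced back, by ester and protecting-group changes and an amide-to-aldehyde reduction, to a ring-opened Weinreb amide and then to an α-methylene γ-lactone. The methylene carbon comes from a Mannich reagent, the 3-methylbutanoate from isovaleric anhydride, and the (S)-carbinol from asymmetric transfer hydrogenation of the aryl ketone.
- Key disconnection C3–C3a: intramolecular Friedel–Crafts attack of the aryl ether ortho carbon on the oxocarbenium ion of a 5-acetoxy-4-aryloxy-γ-butanolide. This gives the cis-fused lactone of (2R,3R)-5-acetyl-2-(carboxymethyl)-2,3-dihydrobenzofuran-3-ol.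
- That acetate comes from a tert-butyl (R)-3-aryloxy-4-oxobutanoate, made by Mitsunobu inversion with 4-hydroxyacetophenone on a derivative of (S)-malic acid 4-tert-butyl ester (from L-aspartic acid 4-tert-butyl ester).
- Feature on which the strategy rests: the chain C3–C2–Cα–CHO (the two sp3 carbons of the dihydrofuran ring, the alkene carbon and the formyl carbon) is the four-carbon chain of malic acid. C2 is its carbinol carbon (aryl ether O1 after inversion); C3 and the formyl carbon are its two carboxyl carbons.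
- Ring order: the benzene ring is bought; the γ-lactone ring is closed first (step 7) as a temporary tether; the dihydrofuran ring is closed second, in the key step; the lactone ring is opened again in step 13.

Key step: step 8

Remark on the chemistry: positions are numbered as in 2,3-dihydrobenzofuran. The malic acid chain is carried as a tert-butyl ester so that the carboxyl group can be freed by acid beside the aldehyde, and no hydride reagent meets the aryl ketone before the key step.

## Route

Step 1
Reactants: 1 L-aspartic acid 4-tert-butyl ester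
Product: 2 (2S)-4-tert-butoxy-2-hydroxy-4-oxobutanoic acid
Conditions: NaNO2, 1 M aq. H2SO4, 0 °C → rt
Reagents that add atoms: water, O
Why: Diazotisation of the α-amino acid passes through an α-lactone formed by the neighbouring carboxylate, so water should replace nitrogen with net retention and give the (S)-malic acid half-ester with its two carboxyl groups already told apart.

Step 2
Reactants: 2 (2S)-4-tert-butoxy-2-hydroxy-4-oxobutanoic acid
Product: 3 tert-butyl (3S)-3,4-dihydroxybutanoate
Conditions: BH3·SMe2, THF, 0 °C → rt; MeOH quench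
Reagents that add atoms: none
Why: Chemoselective borane reduction of a carboxylic acid, which is much faster than reduction of the tert-butyl ester and does not touch the carbinol stereocentre.

Step 3
Reactants: 3 tert-butyl (3S)-3,4-dihydroxybutanoate
Product: 4 tert-butyl (3S)-4-[(tert-butyldimethylsilyl)oxy]-3-hydroxybutanoate
Conditions: TBSCl (1.05 equiv), imidazole, CH2Cl2, 0 °C
Reagents that add atoms: tert-butyldimethylsilyl chloride, CC(C)(C)[Si](C)(C)Cl
Why: Silylation with TBSCl and imidazole should take the primary hydroxyl in preference to the secondary one for steric reasons.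

Step 4
Reactants: 4 tert-butyl (3S)-4-[(tert-butyldimethylsilyl)oxy]-3-hydroxybutanoate; 5 4-hydroxyacetophenone
Product: 6 tert-butyl (3R)-3-(4-acetylphenoxy)-4-[(tert-butyldimethylsilyl)oxy]butanoate
Conditions: PPh3, DIAD, toluene, 0 °C → rt
Reagents that add atoms: none
Why: Mitsunobu etherification, in which the acidic phenol (pKa about 8) displaces the oxyphosphonium group by SN2 with inversion, turning the (S)-carbinol into the (R)-aryl ether that becomes C2 of the target; toluene at low temperature should hold back β-elimination to the crotonate.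

Step 5
Reactants: 6 tert-butyl (3R)-3-(4-acetylphenoxy)-4-[(tert-butyldimethylsilyl)oxy]butanoate
Product: 7 tert-butyl (3R)-3-(4-acetylphenoxy)-4-hydroxybutanoate
Conditions: HF·pyridine, pyridine, THF, 0 °C → rt
Reagents that add atoms: none
Why: Fluoride desilylation with buffered HF·pyridine is not basic enough to expel the β-aryloxide (E1cB) and not acidic enough to cleave the tert-butyl ester, which does not lactonise with the freed alcohol under these conditions.

Step 6
Reactants: 7 tert-butyl (3R)-3-(4-acetylphenoxy)-4-hydroxybutanoate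
Product: 8 tert-butyl (3R)-3-(4-acetylphenoxy)-4-oxobutanoate
Conditions: Dess–Martin periodinane, CH2Cl2, 0 °C → rt
Reagents that add atoms: none
Why: Dess–Martin oxidation stops at the aldehyde under mild, non-basic conditions, so the α-aryloxy stereocentre should not epimerise and the aryl ketone and ester are untouched.

Step 7
Reactants: 8 tert-butyl (3R)-3-(4-acetylphenoxy)-4-oxobutanoate
Product: 10 (4R)-5-acetoxy-4-(4-acetylphenoxy)dihydrofuran-2(3H)-one as anomeric mixture, via pseudo-acid lactol 9 (not isolated)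
Conditions: TFA, CH2Cl2, 0 °C → rt; evaporate; Ac2O, pyridine, DMAP (cat.), CH2Cl2, 0 °C
Reagents that add atoms: acetic anhydride, CC(=O)OC(C)=O
Why: Acidolysis of the tert-butyl ester frees the acid, which closes onto the electron-poor aldehyde as its ring tautomer (the γ-lactone ring), and acetylation fixes this form as the anomeric acetate; C4 is unchanged and the anomeric mixture is of no consequence.

Step 8
Reactants: 10 (4R)-5-acetoxy-4-(4-acetylphenoxy)dihydrofuran-2(3H)-one
Product: 11 lactone of (2R,3R)-5-acetyl-2-(carboxymethyl)-2,3-dihydrobenzofuran-3-ol [(3aR,8bR)-7-acetyl-3a,8b-dihydrofuro[3,2-b][1]benzofuran-2(3H)-one]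
Conditions: SnCl4 (3 equiv), CH2Cl2, −78 → 0 °C
Reagents that add atoms: none
Why: SnCl4 (one equivalent is held by the ketone) ionises the anomeric acetate of either anomer to the O-acyl oxocarbenium ion at lactone C5; the aryl carbon ortho to the ether oxygen (meta to the acetyl group) attacks it and proton loss restores the aromatic ring, an intramolecular Friedel–Crafts alkylation. The closest known reactions are the Friedel–Crafts arylation of pseudo-acid derivatives (3-acetoxyphthalides, mucohalic acids, 5-acyloxybutanolides) and the acid cyclisation of aryloxyacetaldehyde acetals onto the ortho carbon, a closure known for 4-acylphenyl ethers as well. The dihydrofuran ring closes in a 5-exo-trig mode with respect to the C=O+ bond, the attacking arene C=C lying inside the new ring. The new stereocentre C3 is dictated by C2 (the malate carbinol carbon): two fused five-membered rings can only be cis, so both anomers should converge on the (2R,3R) lactone. The step needs ortho regioselectivity, which the tether and the blocked para position secure, and cyclisation must outrun proton loss from C4 to the 4-aryloxybutenolide, which the non-basic medium and low temperature favour; the acetyl group, para to O1, also keeps the benzylic C3–O bond of the product from ionising towards the benzofuran.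

Step 9
Reactants: 11 lactone of (2R,3R)-5-acetyl-2-(carboxymethyl)-2,3-dihydrobenzofuran-3-ol
Product: 12 lactone of (2R,3R)-2-(carboxymethyl)-5-[(1S)-1-hydroxyethyl]-2,3-dihydrobenzofuran-3-ol
Conditions: RuCl[(S,S)-TsDPEN](p-cymene) (1 mol%), HCO2H/Et3N (5:2), CH2Cl2, rt
Reagents that add atoms: none
Why: Noyori asymmetric transfer hydrogenation of the aryl methyl ketone, in which the (S,S)-TsDPEN ruthenium catalyst should deliver hydride to the face that gives the (S)-carbinol by catalyst control while the lactone is inert to formic acid and triethylamine.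

Step 10
Reactants: 12 lactone of (2R,3R)-2-(carboxymethyl)-5-[(1S)-1-hydroxyethyl]-2,3-dihydrobenzofuran-3-ol
Product: 13 lactone of (2R,3R)-5-{(1S)-1-[(tert-butyldimethylsilyl)oxy]ethyl}-2-(carboxymethyl)-2,3-dihydrobenzofuran-3-ol
Conditions: TBSCl, imidazole, DMF, rt
Reagents that add atoms: tert-butyldimethylsilyl chloride, CC(C)(C)[Si](C)(C)Cl
Why: Standard silylation of the secondary benzylic alcohol protects it from the base, the aluminium reagents and the hydride of the following steps.

Step 11
Reactants: 13 lactone of (2R,3R)-5-{(1S)-1-[(tert-butyldimethylsilyl)oxy]ethyl}-2-(carboxymethyl)-2,3-dihydrobenzofuran-3-ol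
Product: 15 α-(dimethylaminomethyl) derivative of lactone 13 (mixture at the new α-carbon), via trimethylsilyl ketene acetal 14 (not isolated)
Conditions: LiN(iPr)2, Me3SiCl (premixed), THF, −78 °C; then CH2=NMe2+ I−, CH2Cl2, −78 °C → rt
Reagents that add atoms: dimethylmethyleneammonium iodide (Eschenmoser's salt), C=[N+](C)C.[I-]
Why: Mannich aminomethylation of a lactone enolate equivalent, in which in-situ silylation traps the enolate as its ketene acetal before it can expel the β-aryloxide, while the cis ring fusion would in any case re-form the same C2 configuration on re-closure; the new centre at Cα is destroyed in step 12.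

Step 12
Reactants: 15 α-(dimethylaminomethyl) derivative of lactone 13
Product: 17 α-methylene lactone [lactone of 2-[(2R,3R)-5-{(1S)-1-[(tert-butyldimethylsilyl)oxy]ethyl}-3-hydroxy-2,3-dihydrobenzofuran-2-yl]prop-2-enoic acid], via trimethylammonium iodide 16 (not isolated)
Conditions: MeI, CH2Cl2, rt; then aq. NaHCO3, rt
Reagents that add atoms: none
Why: Quaternisation followed by E1cB (Hofmann-type) elimination gives the α-methylene lactone, trimethylammonium being a far better leaving group than the ring aryloxide.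

Step 13
Reactants: 17 α-methylene lactone
Product: 18 2-[(2R,3R)-5-{(1S)-1-[(tert-butyldimethylsilyl)oxy]ethyl}-3-hydroxy-2,3-dihydrobenzofuran-2-yl]-N-methoxy-N-methylprop-2-enamide
Conditions: MeNHOMe·HCl, AlMe3, CH2Cl2, 0 °C → rt
Reagents that add atoms: N,O-dimethylhydroxylamine hydrochloride, CNOC.Cl
Why: Weinreb aminolysis, in which the aluminium amide activates the lactone carbonyl and delivers the amine in a 1,2-sense, opening the lactone ring to the acrylamide and freeing the C3 hydroxyl without touching C2 or C3.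

Step 14
Reactants: 18 hydroxy Weinreb amide; 19 isovaleric anhydride (3-methylbutanoic anhydride)
Product: 20 (2R,3R)-5-{(1S)-1-[(tert-butyldimethylsilyl)oxy]ethyl}-2-{3-[methoxy(methyl)amino]-3-oxoprop-1-en-2-yl}-2,3-dihydrobenzofuran-3-yl 3-methylbutanoate
Conditions: Et3N, DMAP (cat.), CH2Cl2, 0 °C → rt
Reagents that add atoms: none
Why: DMAP-catalysed acylation of the secondary benzylic alcohol with the anhydride installs the 3-methylbutanoate and blocks re-lactonisation.

Step 15
Reactants: 20 Weinreb amide ester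
Product: 21 (2R,3R)-5-{(1S)-1-[(tert-butyldimethylsilyl)oxy]ethyl}-2-(3-oxoprop-1-en-2-yl)-2,3-dihydrobenzofuran-3-yl 3-methylbutanoate
Conditions: iBu2AlH (1.2 equiv), THF, −78 °C
Reagents that add atoms: none
Why: Weinreb amide reduction, in which iBu2AlH forms a chelated tetrahedral intermediate that collapses to the enal only on work-up, and at −78 °C in THF the amide should react faster than the hindered secondary ester.

Step 16
Reactants: 21 silyl-protected enal
Product: 22 (2R,3R)-5-[(1S)-1-hydroxyethyl]-2-(3-oxoprop-1-en-2-yl)-2,3-dihydrobenzofuran-3-yl 3-methylbutanoate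
Conditions: HF·pyridine, pyridine, THF, 0 °C → rt
Reagents that add atoms: none
Why: Fluoride desilylation under buffered, weakly acidic conditions should spare the enal, which has no α-hydrogen, and the benzylic ester.

Step 17
Reactants: 22 hydroxy enal
Product: 23 (2R,3R)-5-[(1S)-1-acetoxyethyl]-2-(3-oxoprop-1-en-2-yl)-2,3-dihydrobenzofuran-3-yl 3-methylbutanoate (CNP0252902.1)
Conditions: Ac2O, pyridine, DMAP (cat.), CH2Cl2, 0 °C
Reagents that add atoms: acetic anhydride, CC(=O)OC(C)=O
Why: DMAP-catalysed acetylation of the free secondary alcohol completes the target with retention at the (S)-carbinol carbon.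

## Compound list

1 | L-aspartic acid 4-tert-butyl ester | N[C@@H](CC(=O)OC(C)(C)C)C(=O)O | starting material
2 | (2S)-4-tert-butoxy-2-hydroxy-4-oxobutanoic acid [(S)-malic acid 4-tert-butyl ester] | O[C@@H](CC(=O)OC(C)(C)C)C(=O)O | intermediate
3 | tert-butyl (3S)-3,4-dihydroxybutanoate | CC(C)(C)OC(=O)C[C@H](O)CO | intermediate
4 | tert-butyl (3S)-4-[(tert-butyldimethylsilyl)oxy]-3-hydroxybutanoate | CC(C)(C)OC(=O)C[C@H](O)CO[Si](C)(C)C(C)(C)C | intermediate
5 | 4-hydroxyacetophenone | CC(=O)c1ccc(O)cc1 | starting material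
6 | tert-butyl (3R)-3-(4-acetylphenoxy)-4-[(tert-butyldimethylsilyl)oxy]butanoate | CC(C)(C)OC(=O)C[C@@H](Oc1ccc(C(C)=O)cc1)CO[Si](C)(C)C(C)(C)C | intermediate
7 | tert-butyl (3R)-3-(4-acetylphenoxy)-4-hydroxybutanoate | CC(C)(C)OC(=O)C[C@@H](Oc1ccc(C(C)=O)cc1)CO | intermediate
8 | tert-butyl (3R)-3-(4-acetylphenoxy)-4-oxobutanoate | CC(C)(C)OC(=O)C[C@@H](Oc1ccc(C(C)=O)cc1)C=O | intermediate
9 | (4R)-4-(4-acetylphenoxy)-5-hydroxydihydrofuran-2(3H)-one (pseudo-acid lactol, C5 mixture) | O=C1C[C@@H](Oc2ccc(C(C)=O)cc2)C(O)O1 | intermediate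
10 | (4R)-5-acetoxy-4-(4-acetylphenoxy)dihydrofuran-2(3H)-one (anomeric mixture) | CC(=O)OC1OC(=O)C[C@H]1Oc1ccc(C(C)=O)cc1 | intermediate
11 | lactone of (2R,3R)-5-acetyl-2-(carboxymethyl)-2,3-dihydrobenzofuran-3-ol, cis-fused | O=C1C[C@H]2Oc3ccc(C(C)=O)cc3[C@H]2O1 | intermediate
12 | lactone of (2R,3R)-2-(carboxymethyl)-5-[(1S)-1-hydroxyethyl]-2,3-dihydrobenzofuran-3-ol | O=C1C[C@H]2Oc3ccc([C@H](C)O)cc3[C@H]2O1 | intermediate
13 | lactone of (2R,3R)-5-{(1S)-1-[(tert-butyldimethylsilyl)oxy]ethyl}-2-(carboxymethyl)-2,3-dihydrobenzofuran-3-ol | O=C1C[C@H]2Oc3ccc([C@H](C)O[Si](C)(C)C(C)(C)C)cc3[C@H]2O1 | intermediate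
14 | trimethylsilyl ketene acetal of lactone 13 | C[Si](C)(C)OC1=C[C@H]2Oc3ccc([C@H](C)O[Si](C)(C)C(C)(C)C)cc3[C@H]2O1 | intermediate
15 | α-(dimethylaminomethyl) derivative of lactone 13 (mixture at the α-carbon) | O=C1C(CN(C)C)[C@H]2Oc3ccc([C@H](C)O[Si](C)(C)C(C)(C)C)cc3[C@H]2O1 | intermediate
16 | trimethylammonium iodide from 15 | O=C1C(C[N+](C)(C)C)[C@H]2Oc3ccc([C@H](C)O[Si](C)(C)C(C)(C)C)cc3[C@H]2O1.[I-] | intermediate
17 | α-methylene lactone: lactone of 2-[(2R,3R)-5-{(1S)-1-[(tert-butyldimethylsilyl)oxy]ethyl}-3-hydroxy-2,3-dihydrobenzofuran-2-yl]prop-2-enoic acid | O=C1C(=C)[C@H]2Oc3ccc([C@H](C)O[Si](C)(C)C(C)(C)C)cc3[C@H]2O1 | intermediate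
18 | 2-[(2R,3R)-5-{(1S)-1-[(tert-butyldimethylsilyl)oxy]ethyl}-3-hydroxy-2,3-dihydrobenzofuran-2-yl]-N-methoxy-N-methylprop-2-enamide | C=C(C(=O)N(C)OC)[C@H]1Oc2ccc([C@H](C)O[Si](C)(C)C(C)(C)C)cc2[C@H]1O | intermediate
19 | isovaleric anhydride (3-methylbutanoic anhydride) | CC(C)CC(=O)OC(=O)CC(C)C | starting material
20 | (2R,3R)-5-{(1S)-1-[(tert-butyldimethylsilyl)oxy]ethyl}-2-{3-[methoxy(methyl)amino]-3-oxoprop-1-en-2-yl}-2,3-dihydrobenzofuran-3-yl 3-methylbutanoate | C=C(C(=O)N(C)OC)[C@H]1Oc2ccc([C@H](C)O[Si](C)(C)C(C)(C)C)cc2[C@H]1OC(=O)CC(C)C | intermediate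
21 | (2R,3R)-5-{(1S)-1-[(tert-butyldimethylsilyl)oxy]ethyl}-2-(3-oxoprop-1-en-2-yl)-2,3-dihydrobenzofuran-3-yl 3-methylbutanoate | C=C(C=O)[C@H]1Oc2ccc([C@H](C)O[Si](C)(C)C(C)(C)C)cc2[C@H]1OC(=O)CC(C)C | intermediate
22 | (2R,3R)-5-[(1S)-1-hydroxyethyl]-2-(3-oxoprop-1-en-2-yl)-2,3-dihydrobenzofuran-3-yl 3-methylbutanoate | C=C(C=O)[C@H]1Oc2ccc([C@H](C)O)cc2[C@H]1OC(=O)CC(C)C | intermediate
23 | (2R,3R)-5-[(1S)-1-acetoxyethyl]-2-(3-oxoprop-1-en-2-yl)-2,3-dihydrobenzofuran-3-yl 3-methylbutanoate | C=C(C=O)[C@H]1Oc2ccc([C@H](C)OC(C)=O)cc2[C@H]1OC(=O)CC(C)C | target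

## Step count and risks

Total step count: 17. Longest linear sequence: 17 steps (1 → 23); compounds 5 and 19 are bought and enter in steps 4 and 14.

Steps most likely to fail:

**Step 8 (key cyclisation).** The acetyl-deactivated and Lewis-acid-complexed arene may attack too slowly. The oxocarbenium ion would then lose the C4 proton to give a 4-aryloxybutenolide, with loss of the stereocentre, or the acetate would simply not ionise.

Fallback: the same C3–C3a bond is made by an intramolecular Nozaki–Hiyama–Kishi addition, setting out from 4 and returning at 11.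
- Mitsunobu etherification of 4 with commercial 4'-hydroxy-3'-iodoacetophenone (PPh3, DIAD) should give tert-butyl (3R)-3-(4-acetyl-2-iodophenoxy)-4-[(tert-butyldimethylsilyl)oxy]butanoate F1.
- HF·pyridine should give tert-butyl (3R)-3-(4-acetyl-2-iodophenoxy)-4-hydroxybutanoate F2, and Dess–Martin oxidation tert-butyl (3R)-3-(4-acetyl-2-iodophenoxy)-4-oxobutanoate F3.
- CrCl2 with catalytic NiCl2 in DMF adds the aryl iodide carbon to the aldehyde, chemoselectively over the ketone. This closes the dihydrofuran ring to tert-butyl 2-[(2R,3R)-5-acetyl-3-hydroxy-2,3-dihydrobenzofuran-2-yl]acetate F4, together with its C3 epimer.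
- TFA then cleaves the ester. Only the cis isomer can lactonise, which returns the route to 11; the trans hydroxy acid is removed by base extraction.

**Step 11 (aminomethylation of the lactone).** The enolate, or the ketene acetal under the Mannich conditions, may expel the β-aryloxide (E1cB opening of the dihydrofuran ring) faster than it is trapped, so that no carbon is added.

Fallback: the methylene carbon is added at the aldehyde stage, setting out from 13 and returning at 21.
- Weinreb aminolysis (MeNHOMe·HCl, AlMe3) should give 2-[(2R,3R)-5-{(1S)-1-[(tert-butyldimethylsilyl)oxy]ethyl}-3-hydroxy-2,3-dihydrobenzofuran-2-yl]-N-methoxy-N-methylacetamide F5.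
- Acylation with 19 (Et3N, DMAP) should give its 3-O-(3-methylbutanoate) F6.
- iBu2AlH at −78 °C should give (2R,3R)-5-{(1S)-1-[(tert-butyldimethylsilyl)oxy]ethyl}-2-(2-oxoethyl)-2,3-dihydrobenzofuran-3-yl 3-methylbutanoate F7.
- Organocatalytic α-methylenation of the aldehyde (aqueous formaldehyde, pyrrolidine, propionic acid, iPrOH, 45 °C; Mannich condensation and loss of the amine) should then give 21.

**Step 15 (amide reduction beside the ester).** The conjugated, α-branched Weinreb amide may react too slowly, so that the hydride cleaves the 3-methylbutanoate or adds in a 1,4-sense.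

Fallback: the aldehyde is reached by oxidation instead, setting out from 17 and returning at 21; this also by-passes steps 13 and 14.
- Excess iBu2AlH (CH2Cl2, −78 → 0 °C) should reduce the lactone to (2R,3R)-5-{(1S)-1-[(tert-butyldimethylsilyl)oxy]ethyl}-2-(3-hydroxyprop-1-en-2-yl)-2,3-dihydrobenzofuran-3-ol F8.
- Et3SiCl and imidazole at −40 °C should silylate the primary allylic hydroxyl to give (2R,3R)-5-{(1S)-1-[(tert-butyldimethylsilyl)oxy]ethyl}-2-{3-[(triethylsilyl)oxy]prop-1-en-2-yl}-2,3-dihydrobenzofuran-3-ol F9.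
- Acylation with 19 (Et3N, DMAP) should give its 3-methylbutanoate F10.
- AcOH/THF/H2O should remove only the primary triethylsilyl ether, giving (2R,3R)-5-{(1S)-1-[(tert-butyldimethylsilyl)oxy]ethyl}-2-(3-hydroxyprop-1-en-2-yl)-2,3-dihydrobenzofuran-3-yl 3-methylbutanoate F11.
- MnO2 in CH2Cl2 should oxidise the allylic alcohol to 21.

Further compounds
F1 | step 8 | tert-butyl (3R)-3-(4-acetyl-2-iodophenoxy)-4-[(tert-butyldimethylsilyl)oxy]butanoate | CC(C)(C)OC(=O)C[C@@H](Oc1ccc(C(C)=O)cc1I)CO[Si](C)(C)C(C)(C)C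
F2 | step 8 | tert-butyl (3R)-3-(4-acetyl-2-iodophenoxy)-4-hydroxybutanoate | CC(C)(C)OC(=O)C[C@@H](Oc1ccc(C(C)=O)cc1I)CO
F3 | step 8 | tert-butyl (3R)-3-(4-acetyl-2-iodophenoxy)-4-oxobutanoate | CC(C)(C)OC(=O)C[C@@H](Oc1ccc(C(C)=O)cc1I)C=O
F4 | step 8 | tert-butyl 2-[(2R,3R)-5-acetyl-3-hydroxy-2,3-dihydrobenzofuran-2-yl]acetate | CC(C)(C)OC(=O)C[C@H]1Oc2ccc(C(C)=O)cc2[C@H]1O
F5 | step 11 | 2-[(2R,3R)-5-{(1S)-1-[(tert-butyldimethylsilyl)oxy]ethyl}-3-hydroxy-2,3-dihydrobenzofuran-2-yl]-N-methoxy-N-methylacetamide | CON(C)C(=O)C[C@H]1Oc2ccc([C@H](C)O[Si](C)(C)C(C)(C)C)cc2[C@H]1O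
F6 | step 11 | (2R,3R)-5-{(1S)-1-[(tert-butyldimethylsilyl)oxy]ethyl}-2-{2-[methoxy(methyl)amino]-2-oxoethyl}-2,3-dihydrobenzofuran-3-yl 3-methylbutanoate | CON(C)C(=O)C[C@H]1Oc2ccc([C@H](C)O[Si](C)(C)C(C)(C)C)cc2[C@H]1OC(=O)CC(C)C
F7 | step 11 | (2R,3R)-5-{(1S)-1-[(tert-butyldimethylsilyl)oxy]ethyl}-2-(2-oxoethyl)-2,3-dihydrobenzofuran-3-yl 3-methylbutanoate | O=CC[C@H]1Oc2ccc([C@H](C)O[Si](C)(C)C(C)(C)C)cc2[C@H]1OC(=O)CC(C)C
F8 | step 15 | (2R,3R)-5-{(1S)-1-[(tert-butyldimethylsilyl)oxy]ethyl}-2-(3-hydroxyprop-1-en-2-yl)-2,3-dihydrobenzofuran-3-ol | C=C(CO)[C@H]1Oc2ccc([C@H](C)O[Si](C)(C)C(C)(C)C)cc2[C@H]1O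
F9 | step 15 | (2R,3R)-5-{(1S)-1-[(tert-butyldimethylsilyl)oxy]ethyl}-2-{3-[(triethylsilyl)oxy]prop-1-en-2-yl}-2,3-dihydrobenzofuran-3-ol | C=C(CO[Si](CC)(CC)CC)[C@H]1Oc2ccc([C@H](C)O[Si](C)(C)C(C)(C)C)cc2[C@H]1O
F10 | step 15 | (2R,3R)-5-{(1S)-1-[(tert-butyldimethylsilyl)oxy]ethyl}-2-{3-[(triethylsilyl)oxy]prop-1-en-2-yl}-2,3-dihydrobenzofuran-3-yl 3-methylbutanoate | C=C(CO[Si](CC)(CC)CC)[C@H]1Oc2ccc([C@H](C)O[Si](C)(C)C(C)(C)C)cc2[C@H]1OC(=O)CC(C)C
F11 | step 15 | (2R,3R)-5-{(1S)-1-[(tert-butyldimethylsilyl)oxy]ethyl}-2-(3-hydroxyprop-1-en-2-yl)-2,3-dihydrobenzofuran-3-yl 3-methylbutanoate | C=C(CO)[C@H]1Oc2ccc([C@H](C)O[Si](C)(C)C(C)(C)C)cc2[C@H]1OC(=O)CC(C)C
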